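## Analysis of the target

Target 19 is a 3,3'-linked biflavanone: two identical 7-hydroxy-5-methoxy-2-(4-methoxyphenyl)chroman-4-one units joined through C3. Unprimed locants are used for one chromanone and primed locants for the other; rings A and A' are the fused benzene rings, and "anisyl" is the 4-methoxyphenyl group at C2 and C2'. The four stereocentres C2, C3, C2' and C3' are configured 2S,3R,2'S,3'R, so the molecule is C2-symmetric and each pyranone ring is 2,3-trans, with the anisyl group and the C3–C3' bond equatorial. C3 and C3' lie α to ketones and can settle into this favoured trans arrangement by enolisation. C2 and C2' are benzylic ether carbons and carry the real stereochemical information: the absolute configuration, and the relation of the two halves that separates the target from its meso diastereomer. Sensitive features are the β-aryloxy ketones (retro-oxa-Michael opening in base, with loss of C2), the 4-methoxybenzylic C2–O bonds (ionisation in strong acid), and the oxygen pattern of rings A and A' (5-OMe kept, 7-OH free), which requires a removable group on the 7-oxygens. The difficulty is the central C3–C3' bond between two stereogenic tertiary carbons; a direct union of two flavanone C3 positions would give diastereomer mixtures. The strategy rests on the second pyran ring (O1', C2', C3', C4', C4a', C8a'): O1', C8a', C4a' and C4' are read as an ortho-quinone methide of ring A', and C2'=C3' as a 4-methoxystyrene double bond hanging from C3 of an intact first flavanone.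

## Retrosynthetic reasoning

19 from 18. The two free 7-hydroxyls are masked as benzyl ethers until the end. Benzyl survives the acidic, basic and oxidative steps before it and is removed under neutral conditions that the β-aryloxy ketones tolerate.

18 from 17 and 16. The C4' carbonyl is taken back to a C4'–O single bond, first the alcohol 17 and then the methyl ether 16. This lets ring A' enter at the aldehyde oxidation level, keeps C3' non-enolisable until the last bond-forming events are over, and makes the configuration of C4' irrelevant. Because C3' is created trans to C2', no separate equilibration of C3 and C3' is planned.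

16 from 10 and 13. The bonds C3'–C4' and O1'–C2' are cut. This divides the molecule into flavanone 10, which already holds C2 and C3, and the achiral salicylaldehyde 13. It is preferred over a cut of C3–C3', which would require coupling two α-keto tertiary carbons with no facial bias. The forward reaction has to add the cationic quinone-methide carbon to the alkene carbon next to C3, close the ring through the phenol oxygen on the anisyl-bearing carbon, carry the E geometry into a 2',3'-trans ring, and choose the alkene face under the influence of C3, while leaving the ketone, the C2–O bond and the benzyl ethers untouched.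

10 from 8 and 9. The C2–aryl bond is cut. The forward step is a catalytic enantioselective conjugate addition of boronic acid 9 to the chromone 8; it is the only point where an external source of chirality is needed, and C3 follows by equilibration. It is placed directly before the key step so that the base-sensitive β,γ-unsaturated ketone 10 is not carried through further operations.

8 from 5 and 6, and 5 from 3. The styryl double bond is cut to the 3-formylchromone 5 and the arylacetic acid 6 (condensation with loss of CO2, E-selective). The pyranone C2 and the formyl carbon of 5 are cut back to the methyl ketone 3 (double formylation and cyclisation).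

3 from 2 from 1, and 13 from 12 from 11. In both aromatic building blocks the three hydroxyls are differentiated by two successive O-alkylations, benzyl on the non-chelated 4-hydroxyl and then methyl on one of the two equivalent chelated hydroxyls, which leaves the phenol needed for ring closure.

## Alternatives that were turned down

Alternative 1: Both C4–C4a and both C8a–O1 bonds are cut, so that rings A and A' become arynes and the core becomes the diacid (2E,3E)-2,3-bis(4-methoxybenzylidene)butanedioic acid A1.
- Forward key step: CsF would release the aryne from 5-(benzyloxy)-3-methoxy-2-(trimethylsilyl)phenyl triflate A2. Each carboxylate would add to it and the acyl group would shift to the neighbouring aryl anion, giving the bis(2'-hydroxychalcone) A3. Two oxa-Michael closures would then form the pyranone rings.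
- For it: four bonds in one operation, full use of the symmetry and very few steps. The methoxy group of the aryne also directs the carboxylate to the distal carbon, which is the regiochemistry required.
- Against it: A3 has no stereocentre. All four would be created in reversible phenoxide additions to α-substituted enones, for which no dependable enantioselective catalyst exists and which have no reason to prefer the C2-symmetric over the meso isomer. The hindered, cross-conjugated diacid A1 is also a poor acyl donor and prone to anhydride formation.
- Comparison: on convergence and step count this route is stronger. The chosen route offers instead a defined source of absolute configuration (step 5) and its relay to the second half, which decides the matter for a single enantiomer.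

Alternative 2: C3–C4 and C3'–C4' are cut, leading to the propargylic bis-aryl ether dialdehyde A4.
- Forward key step: with a thiazolium-derived carbene and K2CO3, one formyl group would add as an acyl anion equivalent across the alkyne (6-exo-dig). The second would add to the resulting exocyclic enone in an intramolecular Stetter reaction (6-exo-trig), giving the bis-silyl ether A5 of the target directly.
- For it: C2 and C2' would both come from one enantioselective alkynylation, so no facial selection between the halves is needed, and C3 and C3' would settle by enolisation. The sequence is the shortest of all, and on control of C2' it is stronger than the chosen route.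
- Against it: the aryl ether bonds of A4 sit on carbons that are both propargylic and 4-methoxybenzylic, so their formation is exposed to ionisation and loss of configuration. The formyl groups are electron-rich and flanked by two ortho oxygens, a poor combination for carbene catalysis. The alkyne is internal and branched at both propargylic positions. The intermediate 3-alkylidene flavanone can isomerise under the carbonate base to a 3-alkylflavone, which destroys C2.
- Comparison: three untested events would have to succeed in one flask. The chosen route concentrates the uncertainty in one selectivity question on a known reaction.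

Alternative 3: The aryl ketone bonds C4–C4a and C4'–C4a' are cut, which leads to the cis-fused bis-lactone 2,6-bis(4-methoxyphenyl)-3,7-dioxabicyclo[3.3.0]octane-4,8-dione A6 and the aryllithium A7.
- Forward key step: two equivalents of A7 would open both lactones at −78 °C to the diketo diol A8. The freed alkoxides would later close the pyranone rings by displacing the ortho fluorides, and C3 and C3' would then have to be epimerised.
- For it: the C3–C3' bond and the relation of C2 to C2' are fixed in a rigid bicycle before the arenes arrive. A6 belongs to a familiar class of phenylpropanoid dimers, and four bonds form in two operations, so in convergence it is stronger than the chosen route.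
- Against it: A6 is needed as a single enantiomer, which oxidative dimerisation does not deliver. Each alkoxide freed in the key step is β to a new aryl ketone and can fragment by retro-aldol reaction. The ortho-fluoro aryllithium A7 loses LiF on warming, and a second addition to the ketone competes. The ring closure is a nucleophilic aromatic substitution on a ring bearing two donor groups. The cis ring fusion gives C3 and C3' with the wrong sense, so A8 leads first to 2,3-cis rings.
- Comparison: the chosen route needs more steps for the second half, but uses no organolithium chemistry next to base-labile aldol units and forms the trans rings directly.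

Key step: step 8

Remark on the chemistry: C4' of 16 and 17 is drawn as the 3',4'-trans epimer; the centre is removed in step 10, so either epimer or a mixture serves equally.
Remark on the chemistry: in step 5 the antipode of the chiral diene is chosen that delivers the aryl group to give 2S; both antipodes of such ligands are available.

Step 1
Reactants: 1 2',4',6'-trihydroxyacetophenone
Product: 2 1-[4-(benzyloxy)-2,6-dihydroxyphenyl]ethan-1-one
Conditions: BnBr (1.0 equiv), K2CO3 (1.1 equiv), DMF, 0 °C to rt
Reagents that add atoms: benzyl bromide BrCc1ccccc1
Why: Williamson ether synthesis; the 4-hydroxyl is the most acidic one and the only one not held in a hydrogen bond to the acetyl group, so one equivalent of benzyl bromide with a mild base should alkylate it first.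

Step 2
Reactants: 2 1-[4-(benzyloxy)-2,6-dihydroxyphenyl]ethan-1-one
Product: 3 1-[4-(benzyloxy)-2-hydroxy-6-methoxyphenyl]ethan-1-one
Conditions: MeI (1.1 equiv), K2CO3 (1.2 equiv), acetone, reflux
Reagents that add atoms: iodomethane CI
Why: Williamson ether synthesis; the two remaining hydroxyls are equivalent, and once one is methylated the other is locked in a strong chelate with the ketone, which should stop the reaction at the monomethyl ether.

Step 3
Reactants: 3 1-[4-(benzyloxy)-2-hydroxy-6-methoxyphenyl]ethan-1-one
Product: 5 7-(benzyloxy)-5-methoxy-4-oxo-4H-chromene-3-carbaldehyde, via iminium chloride 4 (not isolated)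
Conditions: POCl3 (3 equiv), DMF, 0 to 50 °C; then H2O, 0 °C to rt
Reagents that add atoms: N,N-dimethylformamide CN(C)C=O; water O
Why: Vilsmeier–Haack reaction: the acetyl methyl group is formylated twice by the chloroiminium salt, the phenol adds to one iminium carbon with loss of dimethylamine to close the pyranone ring, and water hydrolyses 4 to the aldehyde; the ketone deactivates ring A enough to keep formylation on the side chain.

Step 4
Reactants: 5 7-(benzyloxy)-5-methoxy-4-oxo-4H-chromene-3-carbaldehyde; 6 4-methoxyphenylacetic acid
Product: 8 7-(benzyloxy)-5-methoxy-3-[(E)-2-(4-methoxyphenyl)ethenyl]-4H-chromen-4-one, via acrylic acid 7 (not isolated)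
Conditions: 6 (1.5 equiv), KOt-Bu (1.2 equiv), pyridine, reflux
Reagents that add atoms: none
Why: Knoevenagel condensation of the arylacetic acid with the formyl group gives 7; reversible conjugate addition at C2 turns 7 into a vinylogous β-keto acid that loses CO2, and re-formation of the chromone leaves the less hindered E-alkene.

Step 5
Reactants: 8 7-(benzyloxy)-5-methoxy-3-[(E)-2-(4-methoxyphenyl)ethenyl]-4H-chromen-4-one; 9 4-methoxyphenylboronic acid
Product: 10 (2S,3R)-7-(benzyloxy)-5-methoxy-2-(4-methoxyphenyl)-3-[(E)-2-(4-methoxyphenyl)ethenyl]-2,3-dihydro-4H-chromen-4-one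
Conditions: 9 (3 equiv), [RhCl(C2H4)2]2 (3 mol%), chiral diene Ph-bod* (antipode giving 2S, 7 mol%), KOH (0.2 equiv), dioxane/H2O 10:1, 50 °C
Reagents that add atoms: none
Why: Hayashi–Miyaura asymmetric 1,4-addition: the arylrhodium species (monovalent rhodium) inserts the C2=C3 bond with the aryl group going to C2 on the face fixed by the chiral diene (2S), a reaction known for chromones, here with a 3-substituent that slows it but leads to an allyl-stabilised rhodium enolate. Protonation at C3 and enolisation under the mildly basic conditions should leave the diequatorial 2,3-trans isomer (3R).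

Step 6
Reactants: 11 2,4,6-trihydroxybenzaldehyde
Product: 12 4-(benzyloxy)-2,6-dihydroxybenzaldehyde
Conditions: BnBr (1.0 equiv), K2CO3 (1.1 equiv), DMF, 0 °C to rt
Reagents that add atoms: benzyl bromide BrCc1ccccc1
Why: Williamson ether synthesis; the 4-hydroxyl, para to the formyl group and not chelated, is the most acidic and should be benzylated before the two hydrogen-bonded ortho hydroxyls.

Step 7
Reactants: 12 4-(benzyloxy)-2,6-dihydroxybenzaldehyde
Product: 13 4-(benzyloxy)-2-hydroxy-6-methoxybenzaldehyde
Conditions: MeI (1.1 equiv), K2CO3 (1.2 equiv), acetone, reflux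
Reagents that add atoms: iodomethane CI
Why: Williamson ether synthesis; methylation of one of the two equivalent hydroxyls leaves the other as a strongly chelated phenol, which resists further alkylation and is the hydroxyl needed for the ring closure in step 8.

Step 8
Reactants: 10 (2S,3R)-7-(benzyloxy)-5-methoxy-2-(4-methoxyphenyl)-3-[(E)-2-(4-methoxyphenyl)ethenyl]-2,3-dihydro-4H-chromen-4-one; 13 4-(benzyloxy)-2-hydroxy-6-methoxybenzaldehyde
Product: 16 (2S,3R)-7-(benzyloxy)-3-[(2S,3S,4S)-7-(benzyloxy)-4,5-dimethoxy-2-(4-methoxyphenyl)-3,4-dihydro-2H-chromen-3-yl]-5-methoxy-2-(4-methoxyphenyl)-2,3-dihydro-4H-chromen-4-one (2',3'-trans-3',4'-trans), via dimethyl acetal 14 (not isolated), via oxocarbenium triflate 15 (not isolated)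
Conditions: 13 (1.5 equiv), HC(OMe)3 (2 equiv), TfOH (10 mol%), CH2Cl2, rt; then 10, −40 to 0 °C
Reagents that add atoms: trimethyl orthoformate COC(OC)OC
Why: Acid converts 13 and the orthoformate into acetal 14, which ionises to the O-methyl oxocarbenium ion 15, an ortho-quinone methide equivalent stabilised by the free phenol and the two ring ethers. The styryl alkene of 10 attacks the carbenium carbon through the carbon next to C3 (C3'–C4' bond), because only this places the positive charge on the anisyl-bearing carbon; the phenol oxygen then captures that benzylic cation (O1'–C2' bond), so the pyran ring is closed through oxygen as a six-membered ring in an asynchronous inverse-electron-demand hetero-Diels–Alder reaction. This is the known acid-promoted three-component synthesis of 4-alkoxyflavans from salicylaldehydes, orthoformates and β-substituted styrenes, applied here to an alkene that carries a flavanone. C2' and C3' should end trans because the E geometry is transferred and both substituents are equatorial in the chroman formed. The alkene face is chosen by C3: with the C3–H bond eclipsing the double bond, C2 and its equatorial anisyl group cover one face, so the electrophile should arrive past the flat C4 carbonyl, which by analysis of this conformer gives the C3' and hence C2' configuration of the target. C4' forms with the methoxy group trans to C3' or as a mixture, which does not matter since the centre is oxidised in step 10. The step needs chemoselectivity for the one isolated alkene over the aryl ketone and the arenes, which catalytic acid, low temperature and the unreactive vinylogous-ester ketone should secure.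

Step 9
Reactants: 16 flavanone–4'-methoxyflavan cycloadduct (full name in step 8)
Product: 17 (2S,3R)-7-(benzyloxy)-3-[(2S,3S,4S)-7-(benzyloxy)-4-hydroxy-5-methoxy-2-(4-methoxyphenyl)-3,4-dihydro-2H-chromen-3-yl]-5-methoxy-2-(4-methoxyphenyl)-2,3-dihydro-4H-chromen-4-one
Conditions: TsOH·H2O (10 mol%), THF/H2O 4:1, rt to 40 °C
Reagents that add atoms: water O
Why: Acid-catalysed solvolysis: the C4' methoxy group leaves from a benzylic carbon that is ortho and para to three oxygen donors of ring A', and the cation is captured by the large excess of water; the configuration of C4' is irrelevant, while C2' and C3' are not touched.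

Step 10
Reactants: 17 flavanone–flavan-4'-ol (full name in step 9)
Product: 18 (2S,2'S,3R,3'R)-7,7'-bis(benzyloxy)-5,5'-dimethoxy-2,2'-bis(4-methoxyphenyl)-[3,3'-bichromane]-4,4'-dione
Conditions: Dess–Martin periodinane (1.5 equiv), CH2Cl2, 0 °C to rt
Reagents that add atoms: none
Why: Dess–Martin oxidation of the secondary benzylic alcohol to the aryl ketone under nearly neutral conditions; C3' becomes enolisable only now and already has the equatorial, 2',3'-trans arrangement, so no separate equilibration should be needed and the two halves become identical.

Step 11
Reactants: 18 (2S,2'S,3R,3'R)-7,7'-bis(benzyloxy)-5,5'-dimethoxy-2,2'-bis(4-methoxyphenyl)-[3,3'-bichromane]-4,4'-dione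
Product: 19 (2S,2'S,3R,3'R)-7,7'-dihydroxy-5,5'-dimethoxy-2,2'-bis(4-methoxyphenyl)-[3,3'-bichromane]-4,4'-dione (4',4''',5,5''-tetramethylchamaejasmin)
Conditions: H2 (1 atm), 10% Pd/C, EtOAc/MeOH, rt
Reagents that add atoms: none
Why: Hydrogenolysis of the two aryl benzyl ethers on palladium; the methyl ethers and the electron-rich aryl ketones are inert, and stopping at the uptake of two equivalents of hydrogen should spare the benzylic C2–O bonds.

## Compound list

1 | 2',4',6'-trihydroxyacetophenone | CC(=O)c1c(O)cc(O)cc1O | starting material
2 | 1-[4-(benzyloxy)-2,6-dihydroxyphenyl]ethan-1-one | CC(=O)c1c(O)cc(OCc2ccccc2)cc1O | intermediate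
3 | 1-[4-(benzyloxy)-2-hydroxy-6-methoxyphenyl]ethan-1-one | CC(=O)c1c(O)cc(OCc2ccccc2)cc1OC | intermediate
4 | N-{[7-(benzyloxy)-5-methoxy-4-oxo-4H-chromen-3-yl]methylidene}-N-methylmethanaminium chloride (not isolated) | C[N+](C)=Cc1coc2cc(OCc3ccccc3)cc(OC)c2c1=O.[Cl-] | intermediate
5 | 7-(benzyloxy)-5-methoxy-4-oxo-4H-chromene-3-carbaldehyde | O=Cc1coc2cc(OCc3ccccc3)cc(OC)c2c1=O | intermediate
6 | 4-methoxyphenylacetic acid | COc1ccc(CC(=O)O)cc1 | starting material
7 | (2E)-3-[7-(benzyloxy)-5-methoxy-4-oxo-4H-chromen-3-yl]-2-(4-methoxyphenyl)prop-2-enoic acid (not isolated; its geometry has no bearing on the product) | O=C(O)/C(c1ccc(OC)cc1)=C/c1coc2cc(OCc3ccccc3)cc(OC)c2c1=O | intermediate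
8 | 7-(benzyloxy)-5-methoxy-3-[(E)-2-(4-methoxyphenyl)ethenyl]-4H-chromen-4-one | COc1ccc(/C=C/c2coc3cc(OCc4ccccc4)cc(OC)c3c2=O)cc1 | intermediate
9 | 4-methoxyphenylboronic acid | COc1ccc(B(O)O)cc1 | starting material
10 | (2S,3R)-7-(benzyloxy)-5-methoxy-2-(4-methoxyphenyl)-3-[(E)-2-(4-methoxyphenyl)ethenyl]-2,3-dihydro-4H-chromen-4-one | COc1ccc([C@H]2Oc3cc(OCc4ccccc4)cc(OC)c3C(=O)[C@@H]2/C=C/c2ccc(OC)cc2)cc1 | intermediate
11 | 2,4,6-trihydroxybenzaldehyde | O=Cc1c(O)cc(O)cc1O | starting material
12 | 4-(benzyloxy)-2,6-dihydroxybenzaldehyde | O=Cc1c(O)cc(OCc2ccccc2)cc1O | intermediate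
13 | 4-(benzyloxy)-2-hydroxy-6-methoxybenzaldehyde | COc1cc(OCc2ccccc2)cc(O)c1C=O | intermediate
14 | 5-(benzyloxy)-2-(dimethoxymethyl)-3-methoxyphenol (not isolated) | COc1cc(OCc2ccccc2)cc(O)c1C(OC)OC | intermediate
15 | {[4-(benzyloxy)-2-hydroxy-6-methoxyphenyl]methylidene}(methyl)oxonium triflate (not isolated) | COc1cc(OCc2ccccc2)cc(O)c1C=[O+]C.[O-]S(=O)(=O)C(F)(F)F | intermediate
16 | (2S,3R)-7-(benzyloxy)-3-[(2S,3S,4S)-7-(benzyloxy)-4,5-dimethoxy-2-(4-methoxyphenyl)-3,4-dihydro-2H-chromen-3-yl]-5-methoxy-2-(4-methoxyphenyl)-2,3-dihydro-4H-chromen-4-one; C2, C3, C2' and C3' arranged in space as in the target, 4'-OMe trans to the C3' substituent | COc1ccc([C@H]2Oc3cc(OCc4ccccc4)cc(OC)c3C(=O)[C@@H]2[C@H]2[C@H](OC)c3c(OC)cc(OCc4ccccc4)cc3O[C@@H]2c2ccc(OC)cc2)cc1 | intermediate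
17 | (2S,3R)-7-(benzyloxy)-3-[(2S,3S,4S)-7-(benzyloxy)-4-hydroxy-5-methoxy-2-(4-methoxyphenyl)-3,4-dihydro-2H-chromen-3-yl]-5-methoxy-2-(4-methoxyphenyl)-2,3-dihydro-4H-chromen-4-one | COc1ccc([C@H]2Oc3cc(OCc4ccccc4)cc(OC)c3C(=O)[C@@H]2[C@H]2[C@H](O)c3c(OC)cc(OCc4ccccc4)cc3O[C@@H]2c2ccc(OC)cc2)cc1 | intermediate
18 | (2S,2'S,3R,3'R)-7,7'-bis(benzyloxy)-5,5'-dimethoxy-2,2'-bis(4-methoxyphenyl)-[3,3'-bichromane]-4,4'-dione | COc1ccc([C@H]2Oc3cc(OCc4ccccc4)cc(OC)c3C(=O)[C@@H]2[C@H]2C(=O)c3c(OC)cc(OCc4ccccc4)cc3O[C@@H]2c2ccc(OC)cc2)cc1 | intermediate
19 | (2S,2'S,3R,3'R)-7,7'-dihydroxy-5,5'-dimethoxy-2,2'-bis(4-methoxyphenyl)-[3,3'-bichromane]-4,4'-dione (4',4''',5,5''-tetramethylchamaejasmin) | COc1ccc([C@H]2Oc3cc(O)cc(OC)c3C(=O)[C@@H]2[C@H]2C(=O)c3c(OC)cc(O)cc3O[C@@H]2c2ccc(OC)cc2)cc1 | target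

## Step count and least certain steps

Total: 11 steps. Longest linear sequence: 9 steps (steps 1 to 5 and 8 to 11, from 1); the aldehyde branch (steps 6 and 7) joins at step 8.

Step 8 (key step). The most likely failure is poor facial selectivity at the alkene. The preference for the C3–H-eclipsed conformer is only moderate, and ionisation of the new C2'–O1' bond or reversal of the C–C bond formation under acid could erode whatever selectivity is reached, leading to the precursor of the meso diastereomer. Acid-promoted migration of the double bond of 10 into conjugation is a second risk. Fallback, with the face chosen by a catalyst instead of by C3: aldehyde 13 would be reduced with NaBH4 to 5-(benzyloxy)-2-(hydroxymethyl)-3-methoxyphenol F1. The ortho-quinone methide generated from F1 by a chiral BINOL-derived N-triflylphosphoramide would be combined with 10, in the known chiral Brønsted acid-catalysed cycloaddition of ortho-hydroxybenzyl alcohols with styrenes. This should give the 4'-unsubstituted flavan (2S,3R)-7-(benzyloxy)-3-[(2S,3R)-7-(benzyloxy)-5-methoxy-2-(4-methoxyphenyl)-3,4-dihydro-2H-chromen-3-yl]-5-methoxy-2-(4-methoxyphenyl)-2,3-dihydro-4H-chromen-4-one F2. Oxidation of its C4' methylene group with DDQ in CH2Cl2/MeOH, the known C4 functionalisation of 5,7-dioxygenated flavans, would install the methoxy group. The fallback sets out from 10 and 13 and returns to the route at 16.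

Step 5. Insertion of the arylrhodium species into a chromone that is both electron-rich and substituted at C3 may be slow, so that protodeboronation of 9 consumes the reagent. The mildly basic medium may also move the double bond of the product into conjugation, and on to a 3-alkylflavone. Fallback, replacing asymmetric catalysis by resolution: 8 would be treated with 4-methoxyphenylmagnesium bromide and CuI (10 mol%) in THF at −40 °C. After work-up with aqueous NH4Cl this should give the racemic trans ketone, that is 10 together with its enantiomer (2R,3S)-7-(benzyloxy)-5-methoxy-2-(4-methoxyphenyl)-3-[(E)-2-(4-methoxyphenyl)ethenyl]-2,3-dihydro-4H-chromen-4-one F3, which would be removed by preparative chromatography on a chiral stationary phase. The fallback sets out from 8 and returns at 10.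

Step 9. The C4' cation may lose the C3' proton to give a 2H-chromene instead of taking up water, and the 4-methoxybenzylic C2'–O1' bond may ionise in the same medium with epimerisation at C2'. Fallback, omitting the alcohol: 16 would be oxidised directly with DDQ in wet CH2Cl2. Hydride abstraction from C4' and hydrolysis of the methoxycarbenium ion would follow the known oxidative cleavage of electron-rich benzylic ethers, and should give the ketone without any acid. The fallback sets out from 16 and returns at 18, skipping 17; it makes no new compound (F0).

Step 3. The Vilsmeier reagent may attack the free positions of the electron-rich ring A instead of, or in addition to, the acetyl group, which would lower the yield of 5 and complicate its purification. Fallback, building the chromone first and attaching the side chain by cross-coupling: 3 would be condensed with N,N-dimethylformamide dimethyl acetal to the enaminone (2E)-1-[4-(benzyloxy)-2-hydroxy-6-methoxyphenyl]-3-(dimethylamino)prop-2-en-1-one F4. Cyclisation with I2 would give 7-(benzyloxy)-3-iodo-5-methoxy-4H-chromen-4-one F5. Suzuki–Miyaura coupling of F5 with commercially available (E)-2-(4-methoxyphenyl)vinylboronic acid (Pd(PPh3)4, zerovalent palladium, K2CO3, dioxane/H2O, 80 °C) would give the styrylchromone. The fallback sets out from 3 and returns at 8, bypassing 5 and step 4.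

## Further compounds

F1 | step 8 | 5-(benzyloxy)-2-(hydroxymethyl)-3-methoxyphenol | COc1cc(OCc2ccccc2)cc(O)c1CO
F2 | step 8 | (2S,3R)-7-(benzyloxy)-3-[(2S,3R)-7-(benzyloxy)-5-methoxy-2-(4-methoxyphenyl)-3,4-dihydro-2H-chromen-3-yl]-5-methoxy-2-(4-methoxyphenyl)-2,3-dihydro-4H-chromen-4-one | COc1ccc([C@H]2Oc3cc(OCc4ccccc4)cc(OC)c3C(=O)[C@@H]2[C@H]2Cc3c(OC)cc(OCc4ccccc4)cc3O[C@@H]2c2ccc(OC)cc2)cc1
F3 | step 5 | (2R,3S)-7-(benzyloxy)-5-methoxy-2-(4-methoxyphenyl)-3-[(E)-2-(4-methoxyphenyl)ethenyl]-2,3-dihydro-4H-chromen-4-one | COc1ccc([C@@H]2Oc3cc(OCc4ccccc4)cc(OC)c3C(=O)[C@H]2/C=C/c2ccc(OC)cc2)cc1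
F0 | step 9 | none | none
F4 | step 3 | (2E)-1-[4-(benzyloxy)-2-hydroxy-6-methoxyphenyl]-3-(dimethylamino)prop-2-en-1-one | CN(C)/C=C/C(=O)c1c(O)cc(OCc2ccccc2)cc1OC
F5 | step 3 | 7-(benzyloxy)-3-iodo-5-methoxy-4H-chromen-4-one | COc1cc(OCc2ccccc2)cc2occ(I)c(=O)c12
A1 | alternative 1 | (2E,3E)-2,3-bis(4-methoxybenzylidene)butanedioic acid | O=C(O)/C(=C/c1ccc(OC)cc1)C(=C/c1ccc(OC)cc1)\C(=O)O
A2 | alternative 1 | 5-(benzyloxy)-3-methoxy-2-(trimethylsilyl)phenyl trifluoromethanesulfonate | COc1cc(OCc2ccccc2)cc(OS(=O)(=O)C(F)(F)F)c1[Si](C)(C)C
A3 | alternative 1 | (2E,3E)-1,4-bis[4-(benzyloxy)-2-hydroxy-6-methoxyphenyl]-2,3-bis(4-methoxybenzylidene)butane-1,4-dione | O=C(c1c(O)cc(OCc2ccccc2)cc1OC)/C(=C/c1ccc(OC)cc1)C(=C/c1ccc(OC)cc1)\C(=O)c1c(O)cc(OCc2ccccc2)cc1OC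
A4 | alternative 2 | 2,2'-{[(1R,4R)-1,4-bis(4-methoxyphenyl)but-2-yne-1,4-diyl]bis(oxy)}bis[6-methoxy-4-(triisopropylsilyloxy)benzaldehyde] | COc1ccc([C@@H](Oc2cc(O[Si](C(C)C)(C(C)C)C(C)C)cc(OC)c2C=O)C#C[C@H](Oc2cc(O[Si](C(C)C)(C(C)C)C(C)C)cc(OC)c2C=O)c2ccc(OC)cc2)cc1
A5 | alternative 2 | (2S,2'S,3R,3'R)-5,5'-dimethoxy-2,2'-bis(4-methoxyphenyl)-7,7'-bis(triisopropylsilyloxy)-[3,3'-bichromane]-4,4'-dione | COc1ccc([C@H]2Oc3cc(O[Si](C(C)C)(C(C)C)C(C)C)cc(OC)c3C(=O)[C@@H]2[C@H]2C(=O)c3c(OC)cc(O[Si](C(C)C)(C(C)C)C(C)C)cc3O[C@@H]2c2ccc(OC)cc2)cc1
A6 | alternative 3 | cis-fused, C2-symmetric 2,6-bis(4-methoxyphenyl)-3,7-dioxabicyclo[3.3.0]octane-4,8-dione, the enantiomer with the benzylic carbons arranged as C2 and C2' of the target | COc1ccc([C@H]2OC(=O)[C@@H]3[C@@H](c4ccc(OC)cc4)OC(=O)[C@H]23)cc1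
A7 | alternative 3 | [2-fluoro-6-methoxy-4-(triisopropylsilyloxy)phenyl]lithium | [Li]c1c(F)cc(O[Si](C(C)C)(C(C)C)C(C)C)cc1OC
A8 | alternative 3 | 1,4-bis[2-fluoro-6-methoxy-4-(triisopropylsilyloxy)phenyl]-2,3-bis[(S)-hydroxy(4-methoxyphenyl)methyl]butane-1,4-dione, C3 and C3' each epimeric to the target | COc1ccc([C@@H](O)[C@@H](C(=O)c2c(F)cc(O[Si](C(C)C)(C(C)C)C(C)C)cc2OC)[C@H](C(=O)c2c(F)cc(O[Si](C(C)C)(C(C)C)C(C)C)cc2OC)[C@H](O)c2ccc(OC)cc2)cc1
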